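**Assumption:** Stevensine as drawn has no stereocentres, and its only C=C is endocyclic (necessarily Z). "Single enantiomer" therefore reduces to making the one constitutional isomer with the olefin at C4=C5; the route fixes that position by construction.

## Retrosynthetic overview

1. Stevensine ⇐ hydrazinolysis of an imidazo[1,2-a]pyrimidin-3-yl group (masked 2-aminoimidazole), after acid removal of a PMB group from the lactam nitrogen.
2. Azepinone ring (C3a–C4 bond and C4=C5 olefin) ⇐ new Au(I)-catalysed 7-endo-dig hydroarylation of pyrrole C3–H onto a heteroaryl alkyne.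
3. Cyclisation precursor ⇐ amidation of a secondary propargylic amine with 4,5-dibromo-2-(trichloroacetyl)pyrrole.
4. Amine ⇐ Sonogashira coupling of N-PMB-propargylamine with 3-iodoimidazo[1,2-a]pyrimidine.
5. Ring order: pyrrole and imidazole are purchased pre-formed (the imidazole inside the imidazopyrimidine); the azepinone is formed in step 5; the pyrimidine mask is excised last.

## Route

**Step 1**
Reactants: 1 propargylamine; 2 4-methoxybenzaldehyde
Product: 3 N-(4-methoxybenzyl)prop-2-yn-1-amine
Conditions: MeOH, 4 Å MS, rt; then NaBH4, 0 °C → rt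
Reagents that add atoms: none (NaBH4 delivers H only)
Why: Standard reductive amination (imine formation, then borohydride reduction); the terminal alkyne is inert and the PMB group later makes the amide tertiary.

**Step 2**
Reactants: 4 imidazo[1,2-a]pyrimidine
Product: 5 3-iodoimidazo[1,2-a]pyrimidine
Conditions: NIS (1.05 equiv), MeCN, rt, dark
Reagents that add atoms: N-iodosuccinimide, O=C1CCC(=O)N1I
Why: Electrophilic aromatic iodination occurs at C3, the enamine-like and most nucleophilic carbon of the bicycle.

**Step 3**
Reactants: 3 N-(4-methoxybenzyl)prop-2-yn-1-amine; 5 3-iodoimidazo[1,2-a]pyrimidine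
Product: 6 3-(imidazo[1,2-a]pyrimidin-3-yl)-N-(4-methoxybenzyl)prop-2-yn-1-amine
Conditions: Pd(PPh3)2Cl2 (3 mol%), CuI (6 mol%), Et3N, DMF, 40 °C, Ar
Reagents that add atoms: none
Why: Sonogashira coupling of a heteroaryl iodide with a terminal alkyne; the secondary amine is tolerated and no other halide is present at this stage.

**Step 4**
Reactants: 6 (secondary amine); 7 2,2,2-trichloro-1-(4,5-dibromo-1H-pyrrol-2-yl)ethan-1-one
Product: 8 4,5-dibromo-N-[3-(imidazo[1,2-a]pyrimidin-3-yl)prop-2-yn-1-yl]-N-(4-methoxybenzyl)-1H-pyrrole-2-carboxamide
Conditions: Et3N (1.5 equiv), MeCN, 45 °C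
Reagents that add atoms: none
Why: Haloform-type amidation (CCl3⁻ as leaving group) acylates the amine without protecting the pyrrole N–H, and the base is too mild to drive pyrrole-N addition to the alkyne.

**Step 5 (key step)**
Reactants: 8 (alkynyl amide)
Product: 9 2,3-dibromo-4-(imidazo[1,2-a]pyrimidin-3-yl)-7-(4-methoxybenzyl)-6,7-dihydropyrrolo[2,3-c]azepin-8(1H)-one
Conditions: [JohnPhosAu(MeCN)]SbF6 (10 mol%), HFIP (10 equiv), DCE (0.05 M), 60 °C, Ar
Reagents that add atoms: none (cycloisomerisation)
Why: Proposed new method: a donor-heteroaryl-polarised Au(I)-catalysed 7-endo-dig hydroarylation by a halogen-deactivated pyrrole — LAu⁺ π-activates the alkyne, the imidazo[1,2-a]pyrimidin-3-yl donor (reinforced by the inductively withdrawing N-acyl-aminomethyl side) localises positive charge on the heteroaryl-bearing alkyne carbon, the tertiary N-PMB amide populates the rotamer that places this carbon over pyrrole C3 (the only free ring carbon) and prevents neutral oxazine formation by amide-O attack, C3 attacks anti to gold, and rearomatisation plus HFIP-assisted protodeauration (HFIP also H-bonds the basic ring nitrogens so they do not sequester gold) gives the C3a–C4 bond with the olefin fixed at C4=C5 and no stereocentre created; the closest known reaction type is gold-catalysed cycloisomerisation (intramolecular alkyne hydroarylation) of N-propargyl indole-/pyrrole-2-carboxamides, not shown for 4,5-dibromopyrroles or for alkynes bearing a 2-aminoimidazole surrogate.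

**Step 6**
Reactants: 9 (N-PMB lactam)
Product: 10 2,3-dibromo-4-(imidazo[1,2-a]pyrimidin-3-yl)-6,7-dihydropyrrolo[2,3-c]azepin-8(1H)-one
Conditions: TFA/anisole (10:1), 70 °C
Reagents that add atoms: none
Why: Acidolytic N-debenzylation (SN1 loss of the PMB cation, trapped by anisole) while the 2-aminoimidazole is still masked and non-nucleophilic; no silane is used, to avoid ionic hydrogenation of the C4=C5 olefin, and the C–Br bonds and conjugated olefin should tolerate TFA.

**Step 7**
Reactants: 10 (N–H lactam)
Product: 11 stevensine, 4-(2-amino-1H-imidazol-5-yl)-2,3-dibromo-6,7-dihydropyrrolo[2,3-c]azepin-8(1H)-one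
Conditions: N2H4·H2O (20 equiv), EtOH, 90 °C, sealed tube, Ar (O2 excluded)
Reagents that add atoms: none (hydrazine removes C5–C6–C7 of the pyrimidine as pyrazole; the exocyclic NH2 is the former N8)
Why: Hydrazinolytic ring-opening/ring-closure of the pyrimidine ring (ANRORC-type cleavage, a known unmasking of imidazo[1,2-a]pyrimidines) releases the 2-aminoimidazole with the former C3 substituent at C4(5); the lactam, C–Br bonds and the non-electrophilic olefin are inert, and excluding air prevents diimide formation.

## Compound list

1 | propargylamine | C#CCN | starting material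
2 | 4-methoxybenzaldehyde | COc1ccc(C=O)cc1 | starting material
3 | N-(4-methoxybenzyl)prop-2-yn-1-amine | C#CCNCc1ccc(OC)cc1 | intermediate
4 | imidazo[1,2-a]pyrimidine | c1cnc2nccn2c1 | starting material
5 | 3-iodoimidazo[1,2-a]pyrimidine | Ic1cnc2ncccn12 | intermediate
6 | 3-(imidazo[1,2-a]pyrimidin-3-yl)-N-(4-methoxybenzyl)prop-2-yn-1-amine | COc1ccc(CNCC#Cc2cnc3ncccn23)cc1 | intermediate
7 | 2,2,2-trichloro-1-(4,5-dibromo-1H-pyrrol-2-yl)ethan-1-one | O=C(c1cc(Br)c(Br)[nH]1)C(Cl)(Cl)Cl | starting material
8 | 4,5-dibromo-N-[3-(imidazo[1,2-a]pyrimidin-3-yl)prop-2-yn-1-yl]-N-(4-methoxybenzyl)-1H-pyrrole-2-carboxamide | COc1ccc(CN(CC#Cc2cnc3ncccn23)C(=O)c2cc(Br)c(Br)[nH]2)cc1 | intermediate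
9 | 2,3-dibromo-4-(imidazo[1,2-a]pyrimidin-3-yl)-7-(4-methoxybenzyl)-6,7-dihydropyrrolo[2,3-c]azepin-8(1H)-one | COc1ccc(CN2CC=C(c3cnc4ncccn34)c3c(Br)c(Br)[nH]c3C2=O)cc1 | intermediate
10 | 2,3-dibromo-4-(imidazo[1,2-a]pyrimidin-3-yl)-6,7-dihydropyrrolo[2,3-c]azepin-8(1H)-one | O=C1NCC=C(c2cnc3ncccn23)c2c(Br)c(Br)[nH]c21 | intermediate
11 | stevensine | Nc1ncc(C2=CCNC(=O)c3[nH]c(Br)c(Br)c32)[nH]1 | target

## Summary

Total step count: 7.
Longest linear sequence: 6 steps (1 → 3 → 4 → 5 → 6 → 7; the branch through step 2 is also 6).

Three steps most likely to fail: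

1. **Step 5 (proposed new Au 7-endo hydroarylation).** Risks are low nucleophilicity of the dibromopyrrole C3, gold sequestration by the azine nitrogens, and competing 6-exo attack, amide-O attack with loss of PMB, or PMB-ipso attack. Fallback (known chemistry, different approach): drop the alkyne and use the acid-mediated azafulvene route. Amidate 7 with 2-(1,3-dioxolan-2-yl)ethanamine; cyclise the unmasked aldehyde onto pyrrole C3 in MeSO3H and trap the resulting cation with 2-aminoimidazole to give (±)-hymenin (the 4,5-dihydro compound). Then brominate the imidazole (Br2, TFA) and eliminate HBr in hot MeSO3H to reach the C4=C5 olefin of stevensine.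

2. **Step 7 (hydrazinolytic unmasking).** A neutral, C3-hindered imidazopyrimidine may open slowly, and forcing conditions risk side reactions. Fallback: change the surrogate. Couple in step 3 with a Boc-protected 2-amino-4-iodoimidazole (from 2-aminoimidazole hemisulfate by Boc protection, then NIS), so that the amine is released by acid together with the PMB group in one TFA step and no nucleophilic ring degradation is needed.

3. **Step 6 (PMB removal from the lactam in hot TFA).** Cleavage may be sluggish, or acid may cause partial protodebromination or olefin migration. Fallback: change the nitrogen substituent and the cleavage mode. Carry an N-methoxy amide from O-methyl-N-propargylhydroxylamine (acylated with 4,5-dibromopyrrole-2-carbonyl chloride) and cleave the N–O bond reductively with Mo(CO)6 in MeCN/H2O after cyclisation, avoiding strong acid.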